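West cannot have stopped for want of left-handed substrate: its last readings average 13.8% of the substrates charged, less than the half that left-handed substrate makes up.

| flask | left-handed substrate | right-handed substrate | gas | free catalyst | temperature | remark | time |
|---|---|---|---|---|---|---|---|
| west | 1.6 M | 1.6 M | 60 mM (held) | 3.4 mol% | 25 °C | the very flask that is asked about, followed so far |  |
| north-east | 1.6 M | 1.6 M | 60 mM (held) | 3.4 mol% | 31 °C | run made earlier |  |
| flask | 1.6 M | 1.6 M | 60 mM (held) | 3.4 mol% | 25 °C |  | 8.0 d |

| run | time / h | left-handed product / % |
|---|---|---|
| west | 10.0 | 3.9 |
| west | 15.0 | 8.4 |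
| west | 25.0 | 8.1 |
| west | 40.0 | 13.8 |
| west | 72.0 | 13.8 |
| west | 120 | 13.7 |
| north-east | 10.0 | 5.7 |
| north-east | 15.0 | 9.0 |
| north-east | 25.0 | 10.7 |
| north-east | 40.0 | 13.4 |
| north-east | 72.0 | 14.2 |
| north-east | 120 | 13.2 |

(readings scatter by 1 percentage point)

1. left-handed product, in percent of the left-handed substrate and right-handed substrate together first charged, at 8.0 d
2. what to do for the largest gain in left-handed product; "none" if nothing gains more than 2 percentage points (cedar / birch / elm / maple / none)
3. left-handed product present, with what was taken out counted in, in percent of the left-handed substrate and right-handed substrate together first charged, after birch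
4. left-handed product present, with what was taken out counted in, in percent of the left-handed substrate and right-handed substrate together first charged, after maple

- cedar: at 8.0 d add free catalyst, 100% of the amount charged, then wait 4.0 d
- birch: change nothing and wait 4.0 d more
- elm: at 8.0 d take out 90% of the left-handed product then present, then wait 4.0 d
- maple: at 8.0 d raise the temperature by 25 K, then wait 4.0 d

- free catalyst is single-handed; left-handed substrate and right-handed substrate are mirror images of each other, charged as a racemate, each of them at the stated concentration
- at the start none of reagent is dissolved
- what is taken out of left-handed product is counted as made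
- the numbers in the tables scatter by 1 percentage point (one standard deviation)
- on the list of suspects stand: reagent + catalyst intermediate B -> free catalyst + right-handed product; reagent + free catalyst -> spent catalyst; reagent + catalyst intermediate A -> free catalyst + left-handed product; left-handed substrate <-> right-handed substrate; gas <-> reagent; free catalyst + right-handed substrate <-> catalyst intermediate B; free catalyst + left-handed substrate <-> catalyst intermediate A
- additions bring no volume worth counting

So look at free catalyst, charged at 3.4 mol% of left-handed substrate. Write its balance: free catalyst, catalyst intermediate A, catalyst intermediate B and spent catalyst sum to the charge, and no suspect step leaves spent catalyst. West gives 8.10 left-handed product per catalyst charged, a turnover number. From 40.0 h to 120 h west moves 0.1 percentage points, less than the scatter of 1 point, and north-east at 31 °C averages 13.6%. I read that flat stretch as catalyst passed into spent catalyst, so I take 13.8% for now. I expect nothing from birch, elm or maple, since no suspect step leaves spent catalyst or left-handed product. On that count, cedar adds another 13.8%.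

That is the weak link: the count holds c(left-handed substrate) constant, and it falls. Reagent enters once into the step giving left-handed product and once into the step killing free catalyst, so c(reagent) cancels in their ratio. If binding keeps pace, the ratio of catalyst intermediate A to free catalyst follows c(left-handed substrate), and so does product per dead catalyst. Assume roughly that left-handed substrate goes to left-handed product. Then the logarithm of charged over remaining left-handed substrate grows in step with catalyst loading. West gives 9.47 for that slope, the yield constant. Doubling the loading under cedar then gains 10 points, less than 13.8% but above the margin of 2 points. I commit to cedar.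

The forecast gave 13.8% now, 13.8% after birch, 13.9% after maple and cedar as best, on the ground: “Only fresh catalyst restarts production”.

The flask gave 13.2% now, 13.2% after birch and 13.2% after maple; cedar gained 10 points against my 10 points, elm 0 points.

    reagent + catalyst intermediate B → free catalyst + right-handed product (k = 0.00470 M⁻¹ s⁻¹, Ea = 59.0 kJ mol⁻¹)
    reagent + free catalyst → spent catalyst (k = 0.00120 M⁻¹ s⁻¹, Ea = 65.0 kJ mol⁻¹)
    reagent + catalyst intermediate A → free catalyst + left-handed product (k = 0.0110 M⁻¹ s⁻¹, Ea = 67.0 kJ mol⁻¹)
    left-handed substrate ⇌ right-handed substrate (k = 3.40 × 10⁻⁶ s⁻¹, Ea = 99.0 kJ mol⁻¹)
    gas ⇌ reagent, rate k5*(csat - [reagent]) (kL = 2.70 × 10⁻⁴ s⁻¹)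
    free catalyst + right-handed substrate ⇌ catalyst intermediate B (K = 0.730 M⁻¹, k = 0.0320 M⁻¹ s⁻¹, Ea = 70.0 kJ mol⁻¹, ΔH = −11.0 kJ mol⁻¹)
    free catalyst + left-handed substrate ⇌ catalyst intermediate A (K = 0.620 M⁻¹, k = 0.0160 M⁻¹ s⁻¹, Ea = 49.0 kJ mol⁻¹, ΔH = −10.0 kJ mol⁻¹)
    (constants at 25 °C)

On the neighbour flask charged with 14 mol%, the yield constant gives 36.7%, and the simulation gives 36.9%. The west flask itself is at rest. At 192 h spent catalyst is 100%, with free catalyst 0%, catalyst intermediate A 0% and catalyst intermediate B 0%. Left-handed substrate then stands at 39.8%, and at 1920 h it stands at 39.9%, with left-handed product at 13.2%.

The runs come from a simulation for substances that don't exist; the scatter is artificial.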